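**Retrosynthetic overview**

- The target is a 2,2-dimethyl-2H-chromene whose benzene ring carries OH at C5, a 4-hydroxyphenethyl group at C7 and a prenyl group at C8; the last step only removes two methoxymethyl (MOM) ethers.
- The pyran ring is cut at C4–C4a and at O1–C8a. This gives an aryne (triple bond C4a≡C8a) and 3-methylbut-2-enal, joined by formal [2+2] addition to the C=O group, benzoxete opening and oxa-6π ring closure.
- Enabling feature: the adjacent benzene carbons C4a and C8a carry the carbon end and the oxygen end of one five-atom unit (O1–C2(CH3)2–C3=C4) that maps onto the enal. The oxygen on C5, next to C4a, polarises the aryne so that the carbonyl oxygen adds at C8a and the carbon at C4a.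
- The o-silylaryl triflate comes from dihydroresveratrol. C-formylation desymmetrises the resorcinol ring and distinguishes its two OH groups, the CHO group becomes the prenyl group through an o-quinone methide, and carbamate-directed silylation followed by triflation completes the precursor.
- Ring order: both benzene rings are bought; the pyran ring is the only ring formed (step 9).

Key step: step 9

Remark: dihydroresveratrol and 2-methylprop-1-en-1-ylmagnesium bromide (THF solution) are taken as catalogue compounds; the former is also the product of hydrogenating resveratrol over Pd/C.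

**Route**

Step 1
Reactants: 1 dihydroresveratrol (5-[2-(4-hydroxyphenyl)ethyl]benzene-1,3-diol)
Product: 3 2,4-dihydroxy-6-[2-(4-hydroxyphenyl)ethyl]benzaldehyde, via aryl iminium chloride 2 (not isolated)
Conditions: POCl3 (1.3 equiv), DMF (1.5 equiv), MeCN, −15 °C → rt; then H2O, 50 °C
Reagents that add atoms: N,N-dimethylformamide CN(C)C=O; water O
Why: Vilsmeier–Haack formylation; the resorcinol ring is far more nucleophilic than the mono-phenol ring, attack is expected at the position ortho to one OH and para to the other (next to the side chain), and the electron-poor iminium group should stop the reaction after one formylation.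

Step 2
Reactants: 3 2,4-dihydroxy-6-[2-(4-hydroxyphenyl)ethyl]benzaldehyde
Product: 4 2-hydroxy-4-(methoxymethoxy)-6-{2-[4-(methoxymethoxy)phenyl]ethyl}benzaldehyde
Conditions: MOMCl (2.1 equiv), K2CO3, acetone, 0 °C → rt
Reagents that add atoms: chloromethyl methyl ether COCCl
Why: Williamson-type O-alkylation; the OH ortho to the CHO group is held in an intramolecular hydrogen bond and should stay free, so the two oxygens of the resorcinol ring are told apart without a statistical step.

Step 3
Reactants: 4 2-hydroxy-4-(methoxymethoxy)-6-{2-[4-(methoxymethoxy)phenyl]ethyl}benzaldehyde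
Product: 5 tert-butyl 2-formyl-5-(methoxymethoxy)-3-{2-[4-(methoxymethoxy)phenyl]ethyl}phenyl carbonate
Conditions: Boc2O (1.3 equiv), DMAP (10 mol %), CH2Cl2, rt
Reagents that add atoms: di-tert-butyl dicarbonate CC(C)(C)OC(=O)OC(=O)OC(C)(C)C
Why: DMAP-catalysed O-acylation of the remaining phenol gives the aryl tert-butyl carbonate that later acts as the trigger for o-quinone methide formation.

Step 4
Reactants: 5 tert-butyl 2-formyl-5-(methoxymethoxy)-3-{2-[4-(methoxymethoxy)phenyl]ethyl}phenyl carbonate
Product: 6 tert-butyl 2-(hydroxymethyl)-5-(methoxymethoxy)-3-{2-[4-(methoxymethoxy)phenyl]ethyl}phenyl carbonate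
Conditions: BH3·THF, THF, 0 °C; then H2O
Reagents that add atoms: none
Why: borane reduction of the aldehyde proceeds without a free alkoxide, so the carbonate should stay on the phenol oxygen and the benzylic alcohol can be isolated.

Step 5
Reactants: 6 tert-butyl 2-(hydroxymethyl)-5-(methoxymethoxy)-3-{2-[4-(methoxymethoxy)phenyl]ethyl}phenyl carbonate; 7 2-methylprop-1-en-1-ylmagnesium bromide
Product: 9 5-(methoxymethoxy)-3-{2-[4-(methoxymethoxy)phenyl]ethyl}-2-(3-methylbut-2-en-1-yl)phenol, via o-quinone methide 8 (not isolated)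
Conditions: 7 (3 equiv), THF, −78 °C → rt; aq. NH4Cl
Reagents that add atoms: none
Why: anionic o-quinone methide generation and 1,4-addition; the magnesium alkoxide made by the first equivalent of 7 takes over the Boc group, the phenoxide expels tert-butyl carbonate to give 8, and a second equivalent of 7 adds to the exocyclic CH2 with rearomatisation, which turns the one-carbon handle into the prenyl group and frees exactly the phenol that later leaves as triflate.

Step 6
Reactants: 9 5-(methoxymethoxy)-3-{2-[4-(methoxymethoxy)phenyl]ethyl}-2-(3-methylbut-2-en-1-yl)phenol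
Product: 10 5-(methoxymethoxy)-3-{2-[4-(methoxymethoxy)phenyl]ethyl}-2-(3-methylbut-2-en-1-yl)phenyl N-(propan-2-yl)carbamate
Conditions: i-PrNCO (1.5 equiv), Et3N (0.2 equiv), CH2Cl2, rt
Reagents that add atoms: isopropyl isocyanate CC(C)N=C=O
Why: base-catalysed addition of the phenol to the isocyanate gives a carbamate that is a strong ortho-directing group and can later be removed under mild basic conditions.

Step 7
Reactants: 10 5-(methoxymethoxy)-3-{2-[4-(methoxymethoxy)phenyl]ethyl}-2-(3-methylbut-2-en-1-yl)phenyl N-(propan-2-yl)carbamate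
Product: 14 3-(methoxymethoxy)-5-{2-[4-(methoxymethoxy)phenyl]ethyl}-6-(3-methylbut-2-en-1-yl)-2-(trimethylsilyl)phenyl N-(propan-2-yl)carbamate, via N-silyl carbamate 11 (not isolated), via aryllithium 12 (not isolated), via bis-silyl carbamate 13 (not isolated)
Conditions: TBSOTf (1.1 equiv), TMEDA, Et2O, 0 °C → rt; n-BuLi (1.3 equiv), TMEDA, −78 °C; TMSCl, −78 °C → rt; aq. NaHSO4
Reagents that add atoms: chlorotrimethylsilane C[Si](C)(C)Cl
Why: directed ortho-metalation; after N-silylation in the flask the carbamate and the methoxymethoxy group together direct n-BuLi/TMEDA to the ring C–H between them, TMSCl silylates the aryllithium, and the N-silyl group is lost on aqueous work-up.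

Step 8
Reactants: 14 3-(methoxymethoxy)-5-{2-[4-(methoxymethoxy)phenyl]ethyl}-6-(3-methylbut-2-en-1-yl)-2-(trimethylsilyl)phenyl N-(propan-2-yl)carbamate
Product: 16 3-(methoxymethoxy)-5-{2-[4-(methoxymethoxy)phenyl]ethyl}-6-(3-methylbut-2-en-1-yl)-2-(trimethylsilyl)phenyl trifluoromethanesulfonate, via silyl phenol 15 (not isolated)
Conditions: DBU (1.5 equiv), Et2NH (1.2 equiv), MeCN, 40 °C; then PhNTf2 (1.5 equiv), rt
Reagents that add atoms: N-phenylbis(trifluoromethanesulfonimide) O=S(=O)(N(c1ccccc1)S(=O)(=O)C(F)(F)F)C(F)(F)F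
Why: E1cB cleavage of the N-monosubstituted carbamate (the isocyanate is trapped by Et2NH) gives the phenoxide of 15, which is triflated in the same flask before the C–Si bond can migrate or be lost; this is the standard carbamate route to o-silylaryl triflates.

Step 9
Reactants: 16 3-(methoxymethoxy)-5-{2-[4-(methoxymethoxy)phenyl]ethyl}-6-(3-methylbut-2-en-1-yl)-2-(trimethylsilyl)phenyl trifluoromethanesulfonate; 17 3-methylbut-2-enal
Product: 21 5-(methoxymethoxy)-7-{2-[4-(methoxymethoxy)phenyl]ethyl}-2,2-dimethyl-8-(3-methylbut-2-en-1-yl)-2H-chromene, via aryne 18 (not isolated), via benzoxete 19 (not isolated), via o-quinone methide 20 (not isolated)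
Conditions: CsF (3 equiv), MeCN, rt → 50 °C; 16 added slowly to 17 (5 equiv)
Reagents that add atoms: none
Why: Fluoride attack on silicon with loss of triflate gives aryne 18; the carbonyl oxygen of 17 adds to the aryne carbon remote from the methoxymethoxy-bearing carbon, the aryl anion formed next to that oxygen closes onto the oxocarbenium carbon (stepwise formal [2+2]) to benzoxete 19, 4π ring opening gives o-quinone methide 20, and oxa-6π electrocyclisation gives the pyran ring of 21. The closest known reaction type is the annulation of arynes with α,β-unsaturated aldehydes to 2H-chromenes, which for 3-alkoxyarynes shows the same sense of addition. Ring closures: the transient four-membered oxete by collapse of the zwitterion (formal [2+2]), the six-membered pyran by thermal disrotatory 6π electrocyclisation. No stereocentre remains, since the benzoxete carbon is transient and C2 carries two methyl groups. The step needs regioselectivity (oxygen at the aryne carbon next to the prenyl group, carbon at the one next to the methoxymethoxy group), which the inductive distortion of the aryne by the neighbouring C–O bond should secure against the small steric bias of the benzylic CH2 on the other side. It also needs chemoselectivity over ene reactions and over capture of 20 by a second aryne, which slow aryne release into excess 17 and the fast intramolecular ring closure should secure.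

Step 10
Reactants: 21 5-(methoxymethoxy)-7-{2-[4-(methoxymethoxy)phenyl]ethyl}-2,2-dimethyl-8-(3-methylbut-2-en-1-yl)-2H-chromene
Product: 22 7-[2-(4-hydroxyphenyl)ethyl]-2,2-dimethyl-8-(3-methylbut-2-en-1-yl)-2H-chromen-5-ol
Conditions: 3 M aq. HCl (cat.), MeOH, 40 °C
Reagents that add atoms: none
Why: acid-catalysed acetal exchange passes both methoxymethyl groups to methanol; the prenyl group has no free ortho OH to cyclise onto it and the 2,2-dimethylpyran ring should survive these mild conditions.

**Compound list**

1 | dihydroresveratrol, 5-[2-(4-hydroxyphenyl)ethyl]benzene-1,3-diol | Oc1ccc(CCc2cc(O)cc(O)c2)cc1 | starting material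
2 | {2,4-dihydroxy-6-[2-(4-hydroxyphenyl)ethyl]benzylidene}dimethyliminium chloride (not isolated) | C[N+](C)=Cc1c(O)cc(O)cc1CCc1ccc(O)cc1.[Cl-] | intermediate
3 | 2,4-dihydroxy-6-[2-(4-hydroxyphenyl)ethyl]benzaldehyde | O=Cc1c(O)cc(O)cc1CCc1ccc(O)cc1 | intermediate
4 | 2-hydroxy-4-(methoxymethoxy)-6-{2-[4-(methoxymethoxy)phenyl]ethyl}benzaldehyde | O=Cc1c(O)cc(OCOC)cc1CCc1ccc(OCOC)cc1 | intermediate
5 | tert-butyl 2-formyl-5-(methoxymethoxy)-3-{2-[4-(methoxymethoxy)phenyl]ethyl}phenyl carbonate | O=Cc1c(OC(=O)OC(C)(C)C)cc(OCOC)cc1CCc1ccc(OCOC)cc1 | intermediate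
6 | tert-butyl 2-(hydroxymethyl)-5-(methoxymethoxy)-3-{2-[4-(methoxymethoxy)phenyl]ethyl}phenyl carbonate | OCc1c(OC(=O)OC(C)(C)C)cc(OCOC)cc1CCc1ccc(OCOC)cc1 | intermediate
7 | 2-methylprop-1-en-1-ylmagnesium bromide | CC(C)=C[Mg]Br | starting material
8 | 3-(methoxymethoxy)-5-{2-[4-(methoxymethoxy)phenyl]ethyl}-6-methylidenecyclohexa-2,4-dien-1-one (o-quinone methide, not isolated) | C=C1C(=O)C=C(OCOC)C=C1CCc1ccc(OCOC)cc1 | intermediate
9 | 5-(methoxymethoxy)-3-{2-[4-(methoxymethoxy)phenyl]ethyl}-2-(3-methylbut-2-en-1-yl)phenol | CC(C)=CCc1c(O)cc(OCOC)cc1CCc1ccc(OCOC)cc1 | intermediate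
10 | 5-(methoxymethoxy)-3-{2-[4-(methoxymethoxy)phenyl]ethyl}-2-(3-methylbut-2-en-1-yl)phenyl N-(propan-2-yl)carbamate | CC(C)=CCc1c(OC(=O)NC(C)C)cc(OCOC)cc1CCc1ccc(OCOC)cc1 | intermediate
11 | N-[tert-butyl(dimethyl)silyl] derivative of carbamate 10 (not isolated) | CC(C)=CCc1c(OC(=O)N(C(C)C)[Si](C)(C)C(C)(C)C)cc(OCOC)cc1CCc1ccc(OCOC)cc1 | intermediate
12 | aryllithium from 11, lithiated between the carbamate and methoxymethoxy oxygens (not isolated) | CC(C)=CCc1c(OC(=O)N(C(C)C)[Si](C)(C)C(C)(C)C)c([Li])c(OCOC)cc1CCc1ccc(OCOC)cc1 | intermediate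
13 | N-[tert-butyl(dimethyl)silyl] derivative of carbamate 14 (not isolated) | CC(C)=CCc1c(OC(=O)N(C(C)C)[Si](C)(C)C(C)(C)C)c([Si](C)(C)C)c(OCOC)cc1CCc1ccc(OCOC)cc1 | intermediate
14 | 3-(methoxymethoxy)-5-{2-[4-(methoxymethoxy)phenyl]ethyl}-6-(3-methylbut-2-en-1-yl)-2-(trimethylsilyl)phenyl N-(propan-2-yl)carbamate | CC(C)=CCc1c(OC(=O)NC(C)C)c([Si](C)(C)C)c(OCOC)cc1CCc1ccc(OCOC)cc1 | intermediate
15 | 3-(methoxymethoxy)-5-{2-[4-(methoxymethoxy)phenyl]ethyl}-6-(3-methylbut-2-en-1-yl)-2-(trimethylsilyl)phenol (not isolated) | CC(C)=CCc1c(O)c([Si](C)(C)C)c(OCOC)cc1CCc1ccc(OCOC)cc1 | intermediate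
16 | 3-(methoxymethoxy)-5-{2-[4-(methoxymethoxy)phenyl]ethyl}-6-(3-methylbut-2-en-1-yl)-2-(trimethylsilyl)phenyl trifluoromethanesulfonate | CC(C)=CCc1c(OS(=O)(=O)C(F)(F)F)c([Si](C)(C)C)c(OCOC)cc1CCc1ccc(OCOC)cc1 | intermediate
17 | 3-methylbut-2-enal | CC(C)=CC=O | starting material
18 | 3-(methoxymethoxy)-5-{2-[4-(methoxymethoxy)phenyl]ethyl}-6-(3-methylbut-2-en-1-yl)benzyne (not isolated) | CC(C)=CCC1=C(CCc2ccc(OCOC)cc2)C=C(OCOC)C#C1 | intermediate
19 | 3-(methoxymethoxy)-5-{2-[4-(methoxymethoxy)phenyl]ethyl}-6-(3-methylbut-2-en-1-yl)-2-(2-methylprop-1-en-1-yl)-2H-benzo[b]oxete (racemic, not isolated) | CC(C)=CCc1c(CCc2ccc(OCOC)cc2)cc(OCOC)c2c1OC2C=C(C)C | intermediate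
20 | 5-(methoxymethoxy)-3-{2-[4-(methoxymethoxy)phenyl]ethyl}-2-(3-methylbut-2-en-1-yl)-6-(3-methylbut-2-en-1-ylidene)cyclohexa-2,4-dien-1-one (o-quinone methide, not isolated) | CC(C)=CCC1=C(CCc2ccc(OCOC)cc2)C=C(OCOC)C(=CC=C(C)C)C1=O | intermediate
21 | 5-(methoxymethoxy)-7-{2-[4-(methoxymethoxy)phenyl]ethyl}-2,2-dimethyl-8-(3-methylbut-2-en-1-yl)-2H-chromene | CC(C)=CCc1c(CCc2ccc(OCOC)cc2)cc(OCOC)c2c1OC(C)(C)C=C2 | intermediate
22 | 7-[2-(4-hydroxyphenyl)ethyl]-2,2-dimethyl-8-(3-methylbut-2-en-1-yl)-2H-chromen-5-ol | CC(C)=CCc1c(CCc2ccc(O)cc2)cc(O)c2c1OC(C)(C)C=C2 | target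

Total step count: 10
Longest linear sequence: 10 steps (1 → 22)

**Steps most likely to fail**

1. Step 9. The aryl–oxygen bond may form with poor regiocontrol because the attacked carbon sits next to the prenyl-bearing carbon, or the aryne may be diverted by ene reaction with allylic C–H bonds or by capture of the o-quinone methide by a second aryne. The fallback sets out from phenol 9 and closes the pyran ring from the other side. Heating 9 with 3-methylbut-2-enal 17 and PhB(OH)2 in toluene/AcOH should bring about C-alkylation at the only free position ortho to the phenol, dehydration to o-quinone methide 20 and oxa-6π closure. The route is rejoined at 21; this classical phenol–enal chromene annulation makes no compound outside the list (F0).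

2. Step 5. The o-quinone methide may oligomerise before the Grignard reagent adds, or the reagent may attack the carbonate directly. The fallback sets out from alcohol 6 and avoids both the anionic conditions and the quinone methide. Appel bromination (CBr4, PPh3, CH2Cl2, 0 °C) should give tert-butyl 2-(bromomethyl)-5-(methoxymethoxy)-3-{2-[4-(methoxymethoxy)phenyl]ethyl}phenyl carbonate F1. Stille coupling with tributyl(2-methylprop-1-en-1-yl)stannane (Pd(PPh3)4, a zerovalent palladium catalyst, toluene, 80 °C) should give tert-butyl 5-(methoxymethoxy)-3-{2-[4-(methoxymethoxy)phenyl]ethyl}-2-(3-methylbut-2-en-1-yl)phenyl carbonate F2. K2CO3 in MeOH at rt then removes the carbonate, and the route is rejoined at 9.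

3. Step 1. Formylation of the unprotected triphenol may suffer from competing attack between the two OH groups, O-formylation or double formylation. The fallback sets out from 1 and introduces the aldehyde through a halogen–metal exchange. MOMCl/NaH in DMF should give 1,3-bis(methoxymethoxy)-5-{2-[4-(methoxymethoxy)phenyl]ethyl}benzene F3. NBS in MeCN at 0 °C should brominate the doubly activated ring para to one oxygen and ortho to the other, giving 2-bromo-1,5-bis(methoxymethoxy)-3-{2-[4-(methoxymethoxy)phenyl]ethyl}benzene F4. n-BuLi in THF at −78 °C followed by DMF should give 2,4-bis(methoxymethoxy)-6-{2-[4-(methoxymethoxy)phenyl]ethyl}benzaldehyde F5. MgBr2·OEt2 in CH2Cl2 should then remove, under chelation control, only the methoxymethyl group ortho to the CHO group, and the route is rejoined at 4.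

**Further compounds**

F0 | step 9 | none | none
F1 | step 5 | tert-butyl 2-(bromomethyl)-5-(methoxymethoxy)-3-{2-[4-(methoxymethoxy)phenyl]ethyl}phenyl carbonate | BrCc1c(OC(=O)OC(C)(C)C)cc(OCOC)cc1CCc1ccc(OCOC)cc1
F2 | step 5 | tert-butyl 5-(methoxymethoxy)-3-{2-[4-(methoxymethoxy)phenyl]ethyl}-2-(3-methylbut-2-en-1-yl)phenyl carbonate | CC(C)=CCc1c(OC(=O)OC(C)(C)C)cc(OCOC)cc1CCc1ccc(OCOC)cc1
F3 | step 1 | 1,3-bis(methoxymethoxy)-5-{2-[4-(methoxymethoxy)phenyl]ethyl}benzene | COCOc1ccc(CCc2cc(OCOC)cc(OCOC)c2)cc1
F4 | step 1 | 2-bromo-1,5-bis(methoxymethoxy)-3-{2-[4-(methoxymethoxy)phenyl]ethyl}benzene | COCOc1ccc(CCc2cc(OCOC)cc(OCOC)c2Br)cc1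
F5 | step 1 | 2,4-bis(methoxymethoxy)-6-{2-[4-(methoxymethoxy)phenyl]ethyl}benzaldehyde | COCOc1ccc(CCc2cc(OCOC)cc(OCOC)c2C=O)cc1
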